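**Retrosynthetic overview**
1. Both C11=C12 bonds are cut. Two copies of the C15 enynyl phosphonium salt 18 undergo a double Wittig reaction with the C10 dialdehyde 19. The target is C2-symmetric, so one building block serves both ends, and the benzoates are cleaved in the same flask.
2. C8–C9 comes from a Sonogashira coupling of ring alkyne 13 with (E)-3-iodobut-2-en-1-ol 16. The C5 methyl comes from a Negishi methylation of vinyl bromide 11.
3. The cyclohexene ring is not built as a six-membered ring. C5 is inserted as CBr2 into the C4=C6 alkene of cyclopentenyl benzoate 8, and the dibromocyclopropane opens to a ring-enlarged allyl cation that is captured at C4.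
4. Enabling feature: ring atoms C4(O)–C5(C)=C6 form a 2-substituted cyclohex-2-en-1-ol, the signature of a halocyclopropane-to-allyl-cation opening. C3–O next to C4 can carry a participating ester. The quaternary C1 and the alkyne on C6 block and stabilise the other allyl terminus.
5. Ring order: the five-membered ring is bought in 1 and decorated in steps 1–4, with C3 set by CBS reduction. It is enlarged to the six-membered ring in step 5, and no other ring is formed.

Key step: step 5

Remark: carotenoid numbering is used for ring and chain atoms. The SMILES is read as the all-E (3S,4S,3'S,4'S) isomer, in which each 3,4-diol is trans.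

**Step 1**
Reactants: 1 3-ethoxycyclopent-2-en-1-one
Product: 3 3-ethoxy-5,5-dimethylcyclopent-2-en-1-one, via monomethyl enone 2 (not isolated)
Conditions: LDA (1.05 equiv), THF, −78 °C, then MeI; second cycle in the same flask: LDA (1.1 equiv), −78 °C, then MeI, → 0 °C
Reagents that add atoms: iodomethane CI
Why: Stork–Danheiser alkylation: kinetic deprotonation of the vinylogous ester occurs only at the alpha-prime CH2, so two LDA/MeI cycles should build the gem-dimethyl carbon that becomes C1, and no stereocentre survives.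

**Step 2**
Reactants: 3 3-ethoxy-5,5-dimethylcyclopent-2-en-1-one; 4 (triisopropylsilyl)acetylene
Product: 6 4,4-dimethyl-3-[(triisopropylsilyl)ethynyl]cyclopent-2-en-1-one, via tertiary propargylic alcohol 5 (not isolated)
Conditions: 4, n-BuLi, THF, −78 °C; add 3, −78 → 0 °C; then 1 M HCl, THF, rt
Reagents that add atoms: water O
Why: Stork–Danheiser carbonyl transposition: 1,2-addition of the slim lithium acetylide to the carbonyl next to the quaternary carbon, then acid hydrolysis of the enol ether with loss of the tertiary hydroxyl, should place the alkyne on the alkene carbon adjacent to the gem-dimethyl group.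

**Step 3**
Reactants: 6 4,4-dimethyl-3-[(triisopropylsilyl)ethynyl]cyclopent-2-en-1-one
Product: 7 (1S)-4,4-dimethyl-3-[(triisopropylsilyl)ethynyl]cyclopent-2-en-1-ol
Conditions: (R)-2-methyl-CBS-oxazaborolidine (0.2 equiv), catecholborane (1.5 equiv), toluene, −78 °C; aqueous work-up
Reagents that add atoms: none
Why: Corey–Bakshi–Shibata reduction: the enyne-bearing sp2 flank should act as the large group, so the (R)-catalyst should give the (S)-carbinol (future C3), and catecholborane at low temperature spares the alkene and the alkyne.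

**Step 4**
Reactants: 7 (1S)-4,4-dimethyl-3-[(triisopropylsilyl)ethynyl]cyclopent-2-en-1-ol
Product: 8 (1S)-4,4-dimethyl-3-[(triisopropylsilyl)ethynyl]cyclopent-2-en-1-yl benzoate
Conditions: BzCl, Et3N, DMAP (cat.), CH2Cl2, 0 °C → rt
Reagents that add atoms: benzoyl chloride O=C(Cl)c1ccccc1
Why: DMAP-catalysed O-acylation proceeds with retention at the carbinol carbon and installs the ester that later serves both as participating group and as protecting group.

**Step 5**
Reactants: 8 (1S)-4,4-dimethyl-3-[(triisopropylsilyl)ethynyl]cyclopent-2-en-1-yl benzoate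
Product: 11 (1S,2R)-3-bromo-5,5-dimethyl-4-[(triisopropylsilyl)ethynyl]cyclohex-3-ene-1,2-diyl dibenzoate, via dibromocyclopropane 9 (not isolated), via allylic bromide 10 (not isolated)
Conditions: PhHgCBr3 (1.6 equiv), PhH, 80 °C; cool, filter off PhHgBr; AgO2CPh (1.5 equiv), PhH, rt → 60 °C, dark
Reagents that add atoms: phenyl(tribromomethyl)mercury BrC(Br)(Br)[Hg]c1ccccc1; silver benzoate [Ag+].[O-]C(=O)c1ccccc1
Why: PhHgCBr3 releases free CBr2 under neutral, anhydrous conditions (needed because 8 is an ester and because water would divert the later cation to the cis series), and the carbene adds in a cheletropic [2+1] step to the only alkene of 8, anti to the benzoate, while the less nucleophilic, TIPS-shielded alkyne is left alone, giving 9. At 80 °C the endo C–Br bond of 9 ionises in concert with disrotatory two-electron electrocyclic cleavage of the bond shared by the three- and five-membered rings (Woodward–Hoffmann–DePuy rule), helped by the alkynyl group on the bridgehead, so the five-membered ring becomes a six-membered 2-bromoallyl cation in which the carbene carbon is C5. The closest known reaction type is the thermal or silver-promoted ring expansion of 6,6-dibromobicyclo[3.1.0]hexanes to 2-bromocyclohex-2-enyl esters, combined here with Prévost-type acyloxy participation. The six-membered ring is therefore closed by carbene addition plus bridge-bond cleavage and not by a cyclisation, and the only cyclisation is the transient 5-exo attack of the benzoate carbonyl oxygen on C4, which gives a cis-fused 2-phenyl-1,3-dioxolan-2-ylium ion on the face of the C3–O bond. The one new stereocentre, C4, is controlled by C3 through this ion: bromide (to 10) and, after silver ion has pulled bromide off again with anchimeric help, benzoate open it at C4 with inversion, so the C4–O bond ends trans to C3–O as in a 1,2-trans glycosylation, and the configuration of 9 at the former alkene carbons is erased and does not matter. The step needs capture at C4 and not at C6 or the alkyne terminus, which the intramolecular ester, the quaternary C1 and the TIPS group secure, and opening at the allylic C4 and not at C3, which the allylic activation secures and which protects the enantiopurity.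

**Step 6**
Reactants: 11 (1S,2R)-3-bromo-5,5-dimethyl-4-[(triisopropylsilyl)ethynyl]cyclohex-3-ene-1,2-diyl dibenzoate
Product: 12 (1S,2S)-3,5,5-trimethyl-4-[(triisopropylsilyl)ethynyl]cyclohex-3-ene-1,2-diyl dibenzoate
Conditions: MeZnCl (2 equiv), Pd(dppf)Cl2 (5 mol %), THF, 50 °C
Reagents that add atoms: methylzinc chloride C[Zn]Cl
Why: Negishi coupling: oxidative addition of zerovalent palladium into the alkyne-activated C(sp2)–Br bond should outrun ionisation of the hindered allylic benzoate, the organozinc reagent leaves esters and the silylalkyne untouched, and no stereocentre is touched (the C4 descriptor changes only because Br is replaced by C).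

**Step 7**
Reactants: 12 (1S,2S)-3,5,5-trimethyl-4-[(triisopropylsilyl)ethynyl]cyclohex-3-ene-1,2-diyl dibenzoate
Product: 13 (1S,2S)-4-ethynyl-3,5,5-trimethylcyclohex-3-ene-1,2-diyl dibenzoate
Conditions: Bu4NF (1.2 equiv), AcOH (1.2 equiv), THF, 0 °C → rt
Reagents that add atoms: none
Why: Fluoride-induced protodesilylation of the alkynylsilane, with acetic acid buffering so that the benzoates should stay in place.

**Step 8**
Reactants: 14 but-2-yn-1-ol
Product: 16 (E)-3-iodobut-2-en-1-ol, via alkenylzirconocene 15 (not isolated)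
Conditions: Cp2Zr(H)Cl (2.2 equiv), THF, 0 °C → rt; I2, −78 → 0 °C; 1 M HCl work-up
Reagents that add atoms: iodine II
Why: Hydrozirconation–iodinolysis: after metalation of the hydroxyl group, syn addition of Zr–H should place zirconium on the methyl-bearing carbon, away from the bulky zirconium alkoxide, and iodine replaces zirconium with retention to give the E iodide.

**Step 9**
Reactants: 13 (1S,2S)-4-ethynyl-3,5,5-trimethylcyclohex-3-ene-1,2-diyl dibenzoate; 16 (E)-3-iodobut-2-en-1-ol
Product: 17 (1S,2S)-4-[(3E)-5-hydroxy-3-methylpent-3-en-1-yn-1-yl]-3,5,5-trimethylcyclohex-3-ene-1,2-diyl dibenzoate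
Conditions: Pd(PPh3)2Cl2 (3 mol %), CuI (6 mol %), i-Pr2NH, THF, rt, Ar
Reagents that add atoms: none
Why: Sonogashira coupling of a terminal alkyne with an alkenyl iodide runs at room temperature with retention of the alkene geometry (9E) and tolerates the free primary alcohol and the benzoates.

**Step 10**
Reactants: 17 (1S,2S)-4-[(3E)-5-hydroxy-3-methylpent-3-en-1-yn-1-yl]-3,5,5-trimethylcyclohex-3-ene-1,2-diyl dibenzoate
Product: 18 {(2E)-5-[(3S,4S)-3,4-bis(benzoyloxy)-2,6,6-trimethylcyclohex-1-en-1-yl]-3-methylpent-2-en-4-yn-1-yl}triphenylphosphonium bromide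
Conditions: PPh3·HBr (1.05 equiv), CH2Cl2, rt
Reagents that add atoms: triphenylphosphine hydrobromide [Br-].c1ccc(cc1)[PH+](c1ccccc1)c1ccccc1
Why: Acid-mediated substitution of an allylic alcohol by triphenylphosphine (the standard carotenoid phosphonium salt formation) should address only the free primary hydroxyl, whose departure is assisted by the methyl-substituted enyne, while the esterified secondary positions stay untouched.

**Step 11**
Reactants: 18 C15 phosphonium bromide (two equivalents); 19 (2E,4E,6E)-2,7-dimethylocta-2,4,6-trienedial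
Product: 21 (all-E,3S,4S,3'S,4'S)-7,8,7',8'-tetradehydro-β,β-carotene-3,4,3',4'-tetrol, via tetrabenzoate 20 (not isolated)
Conditions: 18 (2.2 equiv), 19, NaOMe (2.5 equiv, added last), CH2Cl2/MeOH, 0 °C → rt, Ar, dark; then more NaOMe, MeOH/THF, rt; brief warming in EtOH (60 °C), crystallisation
Reagents that add atoms: none
Why: Double Wittig olefination of the semistabilised ylide forms both C11=C12 bonds, the sterically hindered 11Z bonds should relax to E on gentle warming, and methoxide then removes the four benzoates by transesterification without touching a stereocentre.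

**Compound list**
1 | 3-ethoxycyclopent-2-en-1-one | CCOC1=CC(=O)CC1 | starting material
2 | 3-ethoxy-5-methylcyclopent-2-en-1-one (racemic) | CCOC1=CC(=O)C(C)C1 | intermediate
3 | 3-ethoxy-5,5-dimethylcyclopent-2-en-1-one | CCOC1=CC(=O)C(C)(C)C1 | intermediate
4 | (triisopropylsilyl)acetylene | C#C[Si](C(C)C)(C(C)C)C(C)C | starting material
5 | 3-ethoxy-5,5-dimethyl-1-[(triisopropylsilyl)ethynyl]cyclopent-2-en-1-ol (racemic) | CCOC1=CC(O)(C#C[Si](C(C)C)(C(C)C)C(C)C)C(C)(C)C1 | intermediate
6 | 4,4-dimethyl-3-[(triisopropylsilyl)ethynyl]cyclopent-2-en-1-one | O=C1C=C(C#C[Si](C(C)C)(C(C)C)C(C)C)C(C)(C)C1 | intermediate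
7 | (1S)-4,4-dimethyl-3-[(triisopropylsilyl)ethynyl]cyclopent-2-en-1-ol | CC1(C)C[C@H](O)C=C1C#C[Si](C(C)C)(C(C)C)C(C)C | intermediate
8 | (1S)-4,4-dimethyl-3-[(triisopropylsilyl)ethynyl]cyclopent-2-en-1-yl benzoate | CC1(C)C[C@H](OC(=O)c2ccccc2)C=C1C#C[Si](C(C)C)(C(C)C)C(C)C | intermediate
9 | (1S,2S,5R)-6,6-dibromo-4,4-dimethyl-5-[(triisopropylsilyl)ethynyl]bicyclo[3.1.0]hexan-2-yl benzoate (CBr2 anti to the benzoate) | CC1(C)C[C@H](OC(=O)c3ccccc3)[C@H]2C(Br)(Br)[C@@]12C#C[Si](C(C)C)(C(C)C)C(C)C | intermediate
10 | (1S,2R)-2,3-dibromo-5,5-dimethyl-4-[(triisopropylsilyl)ethynyl]cyclohex-3-en-1-yl benzoate (trans) | BrC1=C(C#C[Si](C(C)C)(C(C)C)C(C)C)C(C)(C)C[C@H](OC(=O)c2ccccc2)[C@H]1Br | intermediate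
11 | (1S,2R)-3-bromo-5,5-dimethyl-4-[(triisopropylsilyl)ethynyl]cyclohex-3-ene-1,2-diyl dibenzoate (trans) | BrC1=C(C#C[Si](C(C)C)(C(C)C)C(C)C)C(C)(C)C[C@H](OC(=O)c2ccccc2)[C@H]1OC(=O)c3ccccc3 | intermediate
12 | (1S,2S)-3,5,5-trimethyl-4-[(triisopropylsilyl)ethynyl]cyclohex-3-ene-1,2-diyl dibenzoate | CC1=C(C#C[Si](C(C)C)(C(C)C)C(C)C)C(C)(C)C[C@H](OC(=O)c2ccccc2)[C@H]1OC(=O)c3ccccc3 | intermediate
13 | (1S,2S)-4-ethynyl-3,5,5-trimethylcyclohex-3-ene-1,2-diyl dibenzoate | CC1=C(C#C)C(C)(C)C[C@H](OC(=O)c2ccccc2)[C@H]1OC(=O)c3ccccc3 | intermediate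
14 | but-2-yn-1-ol | CC#CCO | starting material
15 | chlorozirconocene alkoxide of (E)-3-(chlorozirconocenyl)but-2-en-1-ol | C/C(=C\CO[Zr](Cl)(C1C=CC=C1)C1C=CC=C1)[Zr](Cl)(C1C=CC=C1)C1C=CC=C1 | intermediate
16 | (E)-3-iodobut-2-en-1-ol | I/C(C)=C/CO | intermediate
17 | (1S,2S)-4-[(3E)-5-hydroxy-3-methylpent-3-en-1-yn-1-yl]-3,5,5-trimethylcyclohex-3-ene-1,2-diyl dibenzoate | CC1=C(C#C/C(C)=C/CO)C(C)(C)C[C@H](OC(=O)c2ccccc2)[C@H]1OC(=O)c3ccccc3 | intermediate
18 | {(2E)-5-[(3S,4S)-3,4-bis(benzoyloxy)-2,6,6-trimethylcyclohex-1-en-1-yl]-3-methylpent-2-en-4-yn-1-yl}triphenylphosphonium bromide | CC1=C(C#C/C(C)=C/C[P+](c2ccccc2)(c2ccccc2)c2ccccc2)C(C)(C)C[C@H](OC(=O)c2ccccc2)[C@H]1OC(=O)c3ccccc3.[Br-] | intermediate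
19 | (2E,4E,6E)-2,7-dimethylocta-2,4,6-trienedial | O=C/C(C)=C/C=C/C=C(\C)C=O | starting material
20 | (all-E,3S,4S,3'S,4'S)-7,8,7',8'-tetradehydro-β,β-carotene-3,4,3',4'-tetrayl tetrabenzoate | CC1=C(C#C/C(C)=C/C=C/C(C)=C/C=C/C=C(C)/C=C/C=C(\C)C#CC2=C(C)[C@H](OC(=O)c3ccccc3)[C@@H](OC(=O)c3ccccc3)CC2(C)C)C(C)(C)C[C@H](OC(=O)c3ccccc3)[C@H]1OC(=O)c4ccccc4 | intermediate
21 | (all-E,3S,4S,3'S,4'S)-7,8,7',8'-tetradehydro-β,β-carotene-3,4,3',4'-tetrol | CC1=C(C#C/C(C)=C/C=C/C(C)=C/C=C/C=C(C)/C=C/C=C(\C)C#CC2=C(C)[C@H](O)[C@@H](O)CC2(C)C)C(C)(C)C[C@H](O)[C@H]1O | target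

**Total step count:** 11. **Longest linear sequence:** 10 (steps 1–7 and 9–11; step 8 is a one-step side branch).

**Steps most likely to fail**

**Step 5.**
- What may go wrong: carbene transfer to the hindered, inductively deactivated enyne alkene may be sluggish. The cation may leak to capture at the propargylic terminus. The dioxolanylium ion may be opened partly at C3, which would erode the enantiopurity.
- Where the fallback runs: it sets out from 7 and comes back at 11. It keeps the halocyclopropane ring enlargement but gives up participation in favour of a stereochemical correction.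
- Alcohol 7 is silylated (TBSCl, imidazole, DMF) to the more electron-rich (1S)-cyclopentenyl tert-butyldimethylsilyl ether F1.
- F1 takes up CBr2 from CHBr3/KOt-Bu in pentane at −20 °C to give the silyloxy dibromocyclopropane F2.
- AgClO4 in aqueous acetone opens F2 to the ring-enlarged 2-bromo-6-silyloxycyclohex-2-en-1-ol F3 as a pair of separable C4 epimers.
- The trans epimer is benzoylated (BzCl, pyridine). The cis epimer is inverted by a Mitsunobu reaction with benzoic acid (PPh3, DIAD). Both converge on the trans 4-benzoate 3-silyl ether F4.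
- HF·pyridine, which spares the alkynyl-TIPS group, frees the C3 hydroxyl to give the hydroxy benzoate F5, and benzoylation returns 11.

**Step 6.**
- What may go wrong: zerovalent palladium may ionise the allylic benzoate, leading through a π-allyl complex to allylic methylation or elimination. This could compete with slow oxidative addition into the flanked C–Br bond.
- Where the fallback runs: it sets out from 11 and comes back at 12. It removes the leaving groups before any palladium chemistry.
- NaOMe/MeOH gives the bromo diol F6.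
- A Suzuki–Miyaura methylation with trimethylboroxine (Pd(dppf)Cl2, K2CO3, aqueous dioxane, 90 °C) on the free diol gives the trimethyl diol F7.
- BzCl/pyridine/DMAP then returns 12.

**Step 3.**
- What may go wrong: facial discrimination may be poor, because the CH2 flank of the ketone carries the neopentyl quaternary carbon and the two flanks differ less in size than in a simple enone.
- Where the fallback runs: it sets out from 6 and comes back at 7. It replaces catalyst control by an enzymatic resolution.
- Luche reduction (NaBH4, CeCl3·7H2O, MeOH, 0 °C) gives the racemic allylic alcohol F8.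
- Candida antarctica lipase B with vinyl acetate in MTBE should, by the Kazlauskas rule, acylate the (R)-enantiomer to the (R)-acetate F9. This leaves the (S)-alcohol 7, which is separated by chromatography.
- The dibenzoate 11 may in addition offer a point for enrichment by crystallisation.

**Further compounds**
F1 | step 5 | tert-butyl({(1S)-4,4-dimethyl-3-[(triisopropylsilyl)ethynyl]cyclopent-2-en-1-yl}oxy)dimethylsilane | CC1(C)C[C@H](O[Si](C)(C)C(C)(C)C)C=C1C#C[Si](C(C)C)(C(C)C)C(C)C
F2 | step 5 | (1S,2S,5R)-6,6-dibromo-2-[(tert-butyldimethylsilyl)oxy]-4,4-dimethyl-5-[(triisopropylsilyl)ethynyl]bicyclo[3.1.0]hexane | CC1(C)C[C@H](O[Si](C)(C)C(C)(C)C)[C@H]2C(Br)(Br)[C@@]12C#C[Si](C(C)C)(C(C)C)C(C)C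
F3 | step 5 | (6S)-2-bromo-6-[(tert-butyldimethylsilyl)oxy]-4,4-dimethyl-3-[(triisopropylsilyl)ethynyl]cyclohex-2-en-1-ol (both C1 epimers) | BrC1=C(C#C[Si](C(C)C)(C(C)C)C(C)C)C(C)(C)C[C@H](O[Si](C)(C)C(C)(C)C)C1O
F4 | step 5 | (1R,6S)-2-bromo-6-[(tert-butyldimethylsilyl)oxy]-4,4-dimethyl-3-[(triisopropylsilyl)ethynyl]cyclohex-2-en-1-yl benzoate | BrC1=C(C#C[Si](C(C)C)(C(C)C)C(C)C)C(C)(C)C[C@H](O[Si](C)(C)C(C)(C)C)[C@H]1OC(=O)c2ccccc2
F5 | step 5 | (1R,6S)-2-bromo-6-hydroxy-4,4-dimethyl-3-[(triisopropylsilyl)ethynyl]cyclohex-2-en-1-yl benzoate | BrC1=C(C#C[Si](C(C)C)(C(C)C)C(C)C)C(C)(C)C[C@H](O)[C@H]1OC(=O)c2ccccc2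
F6 | step 6 | (1S,2R)-3-bromo-5,5-dimethyl-4-[(triisopropylsilyl)ethynyl]cyclohex-3-ene-1,2-diol | BrC1=C(C#C[Si](C(C)C)(C(C)C)C(C)C)C(C)(C)C[C@H](O)[C@H]1O
F7 | step 6 | (1S,2S)-3,5,5-trimethyl-4-[(triisopropylsilyl)ethynyl]cyclohex-3-ene-1,2-diol | CC1=C(C#C[Si](C(C)C)(C(C)C)C(C)C)C(C)(C)C[C@H](O)[C@H]1O
F8 | step 3 | racemic 4,4-dimethyl-3-[(triisopropylsilyl)ethynyl]cyclopent-2-en-1-ol | CC1(C)CC(O)C=C1C#C[Si](C(C)C)(C(C)C)C(C)C
F9 | step 3 | (1R)-4,4-dimethyl-3-[(triisopropylsilyl)ethynyl]cyclopent-2-en-1-yl acetate | CC1(C)C[C@@H](OC(C)=O)C=C1C#C[Si](C(C)C)(C(C)C)C(C)C
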